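## Retrosynthetic overview

1. Target 32 ← LiOH ← methyl ester 31 ← axial hydride delivery to C3 of 29 ← axial alkenyl transfer from trifluoroborate 26 to the C6 peroxycarbenium ion of bis-ketal 15 (convergent union at the quaternary carbon) ← peroxy hemiketal 14.
2. The 1,2-dioxane is the only ring and is not closed at its final size: 14 arises from cyclobutene ester 10 by ozonolysis in methanol, which inserts O–O between C1 and C2 of the four-membered carbocycle (C1, C2, C3, C4 of 10 become C3, C6, C5, C4 of the dioxane).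
3. Enabling feature: the tetrasubstituted C1=C2 double bond inside the cyclobutene ring of 10 (C1 bears the CH2CO2Me arm, C2 the ethyl group). The two-carbon bridge C3–C4 keeps the cleavage termini 1,4-related, so the hydroperoxide at C2 closes on the ketone at C1 as a six-membered ring; C4 is the single stereocentre from which C6 and C3 are later set.
4. 10 ← enol triflate 9 + BrZnCH2CO2Me ← C2-symmetric (2R,4R)-2,4-diethylcyclobutanone 7 ← cyclobutanone 1 by double SAMP-hydrazone ethylation.
5. 26 ← iodide 23 ← alkyne 21 (syn-carbocupration) ← ester 19 (Johnson–Claisen, 1,3-chirality transfer) ← (R)-allylic alcohol 17 ← (E)-pent-2-enal 16 + Et2Zn.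

Key step: step 7

Remark on the chemistry: ring positions of all peroxides are numbered as in the target (O1, O2, C3, C4, C5, C6). The ketal carbons C3 and C6 in 14 and 15, and C3 in 29, are expected as epimer mixtures and are written without configuration, because each is ionised again later.

## Route

Step 1
Reactants: 1 cyclobutanone
Product: 2 (2S)-N-cyclobutylidene-2-(methoxymethyl)pyrrolidin-1-amine
Conditions: SAMP (1.05 equiv), cyclohexane, 4 Å molecular sieves, 60 °C
Reagents that add atoms: (S)-1-amino-2-(methoxymethyl)pyrrolidine (SAMP), SMILES COC[C@@H]1CCCN1N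
Why: Condensation of the unhindered ketone with the hydrazine should give the Enders SAMP hydrazone; no stereocentre is formed.

Step 2
Reactants: 2 (2S)-N-cyclobutylidene-2-(methoxymethyl)pyrrolidin-1-amine
Product: 4 (2S)-N-[(2R)-2-ethylcyclobutylidene]-2-(methoxymethyl)pyrrolidin-1-amine, via lithium azaenolate 3 (not isolated)
Conditions: LiN(iPr)2 (1.1 equiv), THF, 0 °C; EtI, −95 → 20 °C
Reagents that add atoms: iodoethane, SMILES CCI
Why: Enders SAMP-hydrazone alkylation, in which the chelated azaenolate is ethylated on the face dictated by the methoxymethylpyrrolidine auxiliary; by the usual sense of SAMP alkylation of cyclic ketones the new centre should be (R).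

Step 3
Reactants: 4 (2S)-N-[(2R)-2-ethylcyclobutylidene]-2-(methoxymethyl)pyrrolidin-1-amine
Product: 6 (2S)-N-[(2R,4R)-2,4-diethylcyclobutylidene]-2-(methoxymethyl)pyrrolidin-1-amine, via lithium azaenolate 5 (not isolated)
Conditions: LiN(iPr)2 (1.1 equiv), THF, 0 °C; EtI, −95 → 20 °C
Reagents that add atoms: iodoethane, SMILES CCI
Why: Second Enders alkylation at the unsubstituted α′ carbon (the hydrazone N–N bond lies anti to the substituted α carbon); the auxiliary again directs (R), which should give the trans, C2-symmetric hydrazone.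

Step 4
Reactants: 6 (2S)-N-[(2R,4R)-2,4-diethylcyclobutylidene]-2-(methoxymethyl)pyrrolidin-1-amine
Product: 7 (2R,4R)-2,4-diethylcyclobutan-1-one
Conditions: saturated aq. (CO2H)2, Et2O, 20 °C
Reagents that add atoms: water, SMILES O
Why: Two-phase oxalic acid hydrolysis of SAMP hydrazones is the standard epimerisation-free release of the ketone and returns the auxiliary.

Step 5
Reactants: 7 (2R,4R)-2,4-diethylcyclobutan-1-one
Product: 9 (4R)-2,4-diethylcyclobut-1-en-1-yl trifluoromethanesulfonate, via potassium enolate 8 (not isolated)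
Conditions: KN(SiMe3)2 (1.1 equiv), THF, −78 °C; PhNTf2, −78 → 0 °C
Reagents that add atoms: N-phenylbis(trifluoromethanesulfonimide), SMILES O=S(=O)(N(c1ccccc1)S(=O)(=O)C(F)(F)F)C(F)(F)F
Why: Kinetic enolisation and O-triflation; because 7 is C2-symmetric its two α-hydrogens are homotopic, so one enol triflate should result and the untouched α′ carbon keeps its (R) configuration as the only stereocentre (the future C4 of the dioxane).

Step 6
Reactants: 9 (4R)-2,4-diethylcyclobut-1-en-1-yl trifluoromethanesulfonate
Product: 10 methyl 2-[(4R)-2,4-diethylcyclobut-1-en-1-yl]acetate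
Conditions: BrZnCH2CO2Me (from BrCH2CO2Me, Zn, Me3SiCl cat., THF), Pd(PPh3)4 (5 mol %), THF, 60 °C
Reagents that add atoms: methyl bromoacetate (used as its zinc reagent), SMILES COC(=O)CBr
Why: Negishi-type cross-coupling of an alkenyl triflate with a Reformatsky reagent at zerovalent palladium joins the sp2 carbon to the CH2CO2Me unit without touching the stereocentre.

Step 7
Reactants: 10 methyl 2-[(4R)-2,4-diethylcyclobut-1-en-1-yl]acetate
Product: 14 methyl 2-[(4R)-4,6-diethyl-3-hydroxy-6-methoxy-1,2-dioxan-3-yl]acetate, via primary ozonide 11 (not isolated), via keto carbonyl oxide 12 (not isolated), via methoxy hydroperoxide 13 (not isolated)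
Conditions: O3, CH2Cl2–MeOH 4:1, −78 °C; N2 purge; 0 °C, no reductant
Reagents that add atoms: ozone, SMILES [O-][O+]=O; methanol, SMILES CO
Why: Ozone adds to the only C=C by 1,3-dipolar cycloaddition to give primary ozonide 11, whose cycloreversion cuts the C1–C2 bond of the strained four-membered ring to keto carbonyl oxide 12, with the carbonyl oxide expected on the ethyl-bearing carbon, remote from the electron-withdrawing ester arm. Methanol traps 12 as methoxy hydroperoxide 13, whose OOH group adds to the 3-keto ester carbonyl four carbons away (6-exo-trig), so that O–O ends up inserted between the two former alkene carbons and the four-membered carbocycle becomes the six-membered 1,2-dioxane. The closest known reaction type is the Criegee ozonolysis of cycloalkenes in methanol, in which the methoxy hydroperoxide terminus closes on the carbonyl terminus to a cyclic peroxy hemiketal. The new stereocentres C3 and C6 are deliberately not controlled (axial OH and OMe are expected from the anomeric effect), because both are ketal carbons that are ionised again in steps 15 and 16; C4 comes unchanged from 10. The selectivity needed is cleavage of one alkene without epimerisation at C4 and without loss of the peroxide, secured by the absence of any other π bond, by neutral conditions at low temperature and by omitting a reductive work-up.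

Step 8
Reactants: 14 methyl 2-[(4R)-4,6-diethyl-3-hydroxy-6-methoxy-1,2-dioxan-3-yl]acetate
Product: 15 methyl 2-[(4R)-4,6-diethyl-6-methoxy-3-[(triethylsilyl)oxy]-1,2-dioxan-3-yl]acetate
Conditions: Et3SiOTf (1.2 equiv), 2,6-lutidine (2 equiv), CH2Cl2, −78 °C
Reagents that add atoms: triethylsilyl trifluoromethanesulfonate, SMILES CC[Si](CC)(CC)OS(=O)(=O)C(F)(F)F
Why: Silyl etherification of the tertiary hemiketal hydroxyl locks C3 in the cyclic form, so that ring–chain tautomerism cannot open the dioxane while C6 is ionised in step 15.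

Step 9
Reactants: 16 (E)-pent-2-enal
Product: 17 (3R,4E)-hept-4-en-3-ol
Conditions: Et2Zn (2 equiv), (+)-MIB [(2R)-3-exo-morpholinoisoborneol] (4 mol %), hexane–toluene, 0 °C; 1 M HCl quench
Reagents that add atoms: diethylzinc, SMILES CC[Zn]CC
Why: Amino-alcohol-catalysed enantioselective addition of diethylzinc to an enal; (+)-MIB is chosen because its enantiomer delivers (S)-carbinols from aldehydes, so the (R)-allylic alcohol is expected.

Step 10
Reactants: 17 (3R,4E)-hept-4-en-3-ol
Product: 19 ethyl (3R,4E)-3-ethylhept-4-enoate, via ketene acetal 18 (not isolated)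
Conditions: CH3C(OEt)3 (excess), EtCO2H (cat.), 140 °C, removal of EtOH
Reagents that add atoms: triethyl orthoacetate, SMILES CC(OCC)(OCC)OCC
Why: Johnson–Claisen rearrangement through a chair transition state with the carbinol ethyl group equatorial transfers the C–O chirality suprafacially to the new C–C bond, which should give the (R) stereocentre and the (E)-alkene.

Step 11
Reactants: 19 ethyl (3R,4E)-3-ethylhept-4-enoate
Product: 20 (3R,4E)-3-ethylhept-4-enal
Conditions: iBu2AlH (1.05 equiv), CH2Cl2, −78 °C; MeOH, then aq. potassium sodium tartrate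
Reagents that add atoms: none
Why: Low-temperature iBu2AlH reduction of an ester stops at the aldehyde, and the stereocentre is β to the carbonyl and cannot epimerise.

Step 12
Reactants: 20 (3R,4E)-3-ethylhept-4-enal
Product: 21 (4R,5E)-4-ethyloct-5-en-1-yne
Conditions: dimethyl (1-diazo-2-oxopropyl)phosphonate, K2CO3, MeOH, 0 → 20 °C
Reagents that add atoms: dimethyl (1-diazo-2-oxopropyl)phosphonate, SMILES CC(=O)C(=[N+]=[N-])P(=O)(OC)OC
Why: Seyferth–Gilbert homologation in the Ohira–Bestmann variant converts the aldehyde into the terminal alkyne under mild carbonate conditions.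

Step 13
Reactants: 21 (4R,5E)-4-ethyloct-5-en-1-yne
Product: 23 (1E,4R,5E)-2,4-diethyl-1-iodoocta-1,5-diene, via alkenylcopper 22 (not isolated)
Conditions: EtMgBr, CuBr·SMe2, Et2O–Me2S, −45 °C; 21, −25 °C; I2, −78 → 0 °C
Reagents that add atoms: ethylmagnesium bromide, SMILES CC[Mg]Br; iodine, SMILES II
Why: Normant carbocupration adds ethyl and copper syn across the terminal alkyne with copper on the terminal carbon, and iodinolysis with retention should give the iodide in which iodine is cis to the new ethyl group, the geometry the target needs.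

Step 14
Reactants: 23 (1E,4R,5E)-2,4-diethyl-1-iodoocta-1,5-diene
Product: 26 potassium [(1E,4R,5E)-2,4-diethylocta-1,5-dien-1-yl]trifluoroborate, via alkenyllithium 24 (not isolated), via lithium trimethoxyborate 25 (not isolated)
Conditions: tert-butyllithium (2.1 equiv), Et2O, −78 °C; B(OMe)3, −78 → 20 °C; aq. KHF2, MeOH
Reagents that add atoms: trimethyl borate, SMILES COB(OC)OC; potassium hydrogen difluoride, SMILES F.[F-].[K+]
Why: Iodine–lithium exchange with retention of alkene geometry, borylation and fluoride exchange are the standard route to a bench-stable alkenyltrifluoroborate.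

Step 15
Reactants: 15 methyl 2-[(4R)-4,6-diethyl-6-methoxy-3-[(triethylsilyl)oxy]-1,2-dioxan-3-yl]acetate; 26 potassium [(1E,4R,5E)-2,4-diethylocta-1,5-dien-1-yl]trifluoroborate
Product: 29 methyl 2-[(4R,6S)-6-[(1E,4R,5E)-2,4-diethylocta-1,5-dien-1-yl]-4,6-diethyl-3-[(triethylsilyl)oxy]-1,2-dioxan-3-yl]acetate, via alkenyldifluoroborane 27 (not isolated), via peroxycarbenium ion 28 (not isolated)
Conditions: BF3·OEt2 (2.5 equiv), CH2Cl2–MeCN, −78 → −40 °C; cold aq. NaHCO3 quench
Reagents that add atoms: none
Why: Proposed new method: BF3 removes fluoride from 26 to give alkenyldifluoroborane 27, which ionises the electron-rich tertiary C6–OMe ketal (the C3 silyl ketal is deactivated by the adjacent ester arm) to peroxycarbenium ion 28 paired with the alkenyl(methoxy)borate, and the alkenyl group is transferred to C6 by ipso substitution with retention of alkene geometry. The closest known reaction types are the BF3-mediated coupling of potassium alkenyltrifluoroborates with oxocarbenium ions from acetals, and the Lewis-acid-mediated addition of allylsilanes, silyl enol ethers and alkenes to ketone-derived peroxycarbenium ions. C6 should be set by axial attack on the half-chair of 28 anti to the pseudo-equatorial C4 ethyl group (attack syn to it would develop a 1,3-diaxial clash), which places the alkenyl group axial and trans to that ethyl group, i.e. (6S).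

Step 16
Reactants: 29 methyl 2-[(4R,6S)-6-[(1E,4R,5E)-2,4-diethylocta-1,5-dien-1-yl]-4,6-diethyl-3-[(triethylsilyl)oxy]-1,2-dioxan-3-yl]acetate
Product: 31 methyl 2-[(3S,4R,6S)-6-[(1E,4R,5E)-2,4-diethylocta-1,5-dien-1-yl]-4,6-diethyl-1,2-dioxan-3-yl]acetate, via peroxycarbenium ion 30 (not isolated)
Conditions: Et3SiH (3 equiv), Me3SiOTf (0.2 equiv), CH2Cl2, −78 → −40 °C; Et3N, then aq. NaHCO3
Reagents that add atoms: none
Why: Silyl-triflate-promoted ionisation of the C3 silyl ketal and silane reduction of the resulting cation (ionic reduction as in Kishi's lactol reductions and in silane trapping of peroxycarbenium ions); hydride should enter axially on the half-chair that keeps the C4 and C6 ethyl groups equatorial, on the face away from the axial C6 alkenyl group, leaving CH2CO2Me equatorial and trans to the C4 ethyl group, i.e. (3S).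

Step 17
Reactants: 31 methyl 2-[(3S,4R,6S)-6-[(1E,4R,5E)-2,4-diethylocta-1,5-dien-1-yl]-4,6-diethyl-1,2-dioxan-3-yl]acetate
Product: 32 2-[(3S,4R,6S)-6-[(1E,4R,5E)-2,4-diethylocta-1,5-dien-1-yl]-4,6-diethyl-1,2-dioxan-3-yl]acetic acid
Conditions: LiOH, THF–MeOH–H2O, 0 °C; then 1 M HCl to pH 3
Reagents that add atoms: lithium hydroxide, SMILES [Li+].[OH-]
Why: Mild saponification of the methyl ester, as used for peroxy esters of this family, should leave the dialkyl peroxide and all stereocentres untouched at 0 °C.

## Compound list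

1 | cyclobutanone | O=C1CCC1 | starting material
2 | (2S)-N-cyclobutylidene-2-(methoxymethyl)pyrrolidin-1-amine | COC[C@@H]1CCCN1N=C1CCC1 | intermediate
3 | lithium azaenolate of 2 | COC[C@@H]1CCCN1N([Li])C1=CCC1 | intermediate
4 | (2S)-N-[(2R)-2-ethylcyclobutylidene]-2-(methoxymethyl)pyrrolidin-1-amine | COC[C@@H]1CCCN1N=C1[C@H](CC)CC1 | intermediate
5 | lithium azaenolate of 4 (deprotonated at the unsubstituted α′ carbon) | COC[C@@H]1CCCN1N([Li])C1=CC[C@H]1CC | intermediate
6 | (2S)-N-[(2R,4R)-2,4-diethylcyclobutylidene]-2-(methoxymethyl)pyrrolidin-1-amine | COC[C@@H]1CCCN1N=C1[C@H](CC)C[C@H]1CC | intermediate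
7 | (2R,4R)-2,4-diethylcyclobutan-1-one | O=C1[C@H](CC)C[C@H]1CC | intermediate
8 | potassium enolate of 7 | [K+].[O-]C1=C(CC)C[C@H]1CC | intermediate
9 | (4R)-2,4-diethylcyclobut-1-en-1-yl trifluoromethanesulfonate | CCC1=C(OS(=O)(=O)C(F)(F)F)[C@H](CC)C1 | intermediate
10 | methyl 2-[(4R)-2,4-diethylcyclobut-1-en-1-yl]acetate | CCC1=C(CC(=O)OC)[C@H](CC)C1 | intermediate
11 | primary ozonide of 10: methyl 2-[(7R)-5,7-diethyl-2,3,4-trioxabicyclo[3.2.0]heptan-1-yl]acetate | CCC12C[C@@H](CC)C1(CC(=O)OC)OOO2 | intermediate
12 | keto carbonyl oxide: the C6 carbonyl oxide of methyl (4R)-4-ethyl-3,6-dioxooctanoate | CCC(=[O+][O-])C[C@@H](CC)C(=O)CC(=O)OC | intermediate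
13 | methyl (4R)-4-ethyl-6-hydroperoxy-6-methoxy-3-oxooctanoate | CCC(OC)(OO)C[C@@H](CC)C(=O)CC(=O)OC | intermediate
14 | methyl 2-[(4R)-4,6-diethyl-3-hydroxy-6-methoxy-1,2-dioxan-3-yl]acetate (C3 and C6 epimers) | CCC1(OC)C[C@@H](CC)C(O)(CC(=O)OC)OO1 | intermediate
15 | methyl 2-[(4R)-4,6-diethyl-6-methoxy-3-[(triethylsilyl)oxy]-1,2-dioxan-3-yl]acetate (C3 and C6 epimers) | CCC1(OC)C[C@@H](CC)C(O[Si](CC)(CC)CC)(CC(=O)OC)OO1 | intermediate
16 | (E)-pent-2-enal | CC/C=C/C=O | starting material
17 | (3R,4E)-hept-4-en-3-ol | CC/C=C/[C@H](O)CC | intermediate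
18 | (3R,4E)-3-[(1-ethoxyethenyl)oxy]hept-4-ene | CC/C=C/[C@H](OC(=C)OCC)CC | intermediate
19 | ethyl (3R,4E)-3-ethylhept-4-enoate | CC/C=C/[C@H](CC)CC(=O)OCC | intermediate
20 | (3R,4E)-3-ethylhept-4-enal | CC/C=C/[C@H](CC)CC=O | intermediate
21 | (4R,5E)-4-ethyloct-5-en-1-yne | CC/C=C/[C@H](CC)CC#C | intermediate
22 | [(1E,4R,5E)-2,4-diethylocta-1,5-dien-1-yl]copper | CC/C=C/[C@H](CC)C/C(CC)=C/[Cu] | intermediate
23 | (1E,4R,5E)-2,4-diethyl-1-iodoocta-1,5-diene | CC/C=C/[C@H](CC)C/C(CC)=C/I | intermediate
24 | [(1E,4R,5E)-2,4-diethylocta-1,5-dien-1-yl]lithium | CC/C=C/[C@H](CC)C/C(CC)=C/[Li] | intermediate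
25 | lithium [(1E,4R,5E)-2,4-diethylocta-1,5-dien-1-yl]trimethoxyborate | CC/C=C/[C@H](CC)C/C(CC)=C/[B-](OC)(OC)OC.[Li+] | intermediate
26 | potassium [(1E,4R,5E)-2,4-diethylocta-1,5-dien-1-yl]trifluoroborate | CC/C=C/[C@H](CC)C/C(CC)=C/[B-](F)(F)F.[K+] | intermediate
27 | [(1E,4R,5E)-2,4-diethylocta-1,5-dien-1-yl]difluoroborane | CC/C=C/[C@H](CC)C/C(CC)=C/B(F)F | intermediate
28 | C6 peroxycarbenium ion from 15 (O1=C6 cation; C3 silyl ketal intact) | CCC1=[O+]OC(O[Si](CC)(CC)CC)(CC(=O)OC)[C@H](CC)C1 | intermediate
29 | methyl 2-[(4R,6S)-6-[(1E,4R,5E)-2,4-diethylocta-1,5-dien-1-yl]-4,6-diethyl-3-[(triethylsilyl)oxy]-1,2-dioxan-3-yl]acetate (C3 epimers) | CC/C=C/[C@H](CC)C/C(=C/[C@]1(CC)C[C@@H](CC)C(O[Si](CC)(CC)CC)(CC(=O)OC)OO1)CC | intermediate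
30 | C3 peroxycarbenium ion from 29 (O2=C3 cation bearing CH2CO2Me) | CC/C=C/[C@H](CC)C/C(=C/[C@]1(CC)C[C@@H](CC)C(CC(=O)OC)=[O+]O1)CC | intermediate
31 | methyl 2-[(3S,4R,6S)-6-[(1E,4R,5E)-2,4-diethylocta-1,5-dien-1-yl]-4,6-diethyl-1,2-dioxan-3-yl]acetate | CC/C=C/[C@H](CC)C/C(=C/[C@]1(CC)C[C@@H](CC)[C@H](CC(=O)OC)OO1)CC | intermediate
32 | 2-[(3S,4R,6S)-6-[(1E,4R,5E)-2,4-diethylocta-1,5-dien-1-yl]-4,6-diethyl-1,2-dioxan-3-yl]acetic acid | CC/C=C/[C@H](CC)C/C(=C/[C@]1(CC)C[C@@H](CC)[C@H](CC(=O)O)OO1)CC | target

## Step count and risks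

Total step count: 17. Longest linear sequence: 11 steps (steps 1–8 and 15–17, from cyclobutanone); the side-chain branch is steps 9–14.

Steps most likely to fail:

1. Step 15 (Proposed new method). The alkenylborane may be protodeboronated before C–C bond formation, ionisation may occur at C3 instead of C6, or the facial selectivity at the C6 cation may be poor. The fallback makes the C6–alkenyl bond by carbonyl addition before the peroxide exists, using known chemistry. It sets out from 10 and 23. Cyclobutene 10 is ozonised in CH2Cl2 and reduced with Me2S to methyl (4R)-4-ethyl-3,6-dioxooctanoate F1. Its 3-keto ester is masked as the sodium enolate (NaH), and alkenyllithium 24 (from 23 and tert-butyllithium, transmetalated with CeCl3) adds to the remaining ethyl ketone to give methyl (4R,7E,10R,11E)-4,6,8,10-tetraethyl-6-hydroxy-3-oxotetradeca-7,11-dienoate F2 as both C6 epimers. Acid-catalysed perhydrolysis (anhydrous H2O2 in Et2O, TsOH cat.) converts the 3-ketone into its perhydrate, whose OOH group captures the tertiary allylic cation at C6 in a six-membered closure to give methyl 2-[(4R)-6-[(1E,4R,5E)-2,4-diethylocta-1,5-dien-1-yl]-4,6-diethyl-3-hydroxy-1,2-dioxan-3-yl]acetate F3. After separation of the C6 epimers and silylation as in step 8, the (6S) isomer is 29, where the route is rejoined. This fallback gives up stereocontrol at C6 and pays for it with a separation.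

2. Step 16. The silyl triflate may ionise the tertiary allylic C6–O bond instead of the C3 ketal (loss of configuration at C6 or ring cleavage), or silanol may be eliminated from C3 toward the exocyclic enol ether. The fallback brings the hydrogen at C3 in from the start and attaches the acetate arm before the alkenyl group, so that no Lewis acid is needed once the allylic peroxide exists. It sets out from 9. The triflate is reduced (Pd(OAc)2, PPh3, HCO2H, Et3N) to (3R)-1,3-diethylcyclobut-1-ene F4. Ozonolysis in CH2Cl2–MeOH as in step 7 should give (4R)-4,6-diethyl-6-methoxy-1,2-dioxan-3-ol F5. Wittig olefination of this peroxy lactol with Ph3P=CHCO2Me opens it to methyl (2E,4R)-4-ethyl-6-hydroperoxy-6-methoxyoct-2-enoate F6, and base (Et2NH, CF3CH2OH) closes it again by intramolecular oxa-Michael addition to methyl 2-[(3S,4R)-4,6-diethyl-6-methoxy-1,2-dioxan-3-yl]acetate F7. The 3,4-trans isomer (both substituents equatorial) should be favoured under equilibrating conditions, though less decisively than by the axial hydride delivery of the main route. Alkenylation of F7 with 26 under the conditions of step 15 returns to the route at 31.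

3. Step 8. The silyl triflate may capture the open-chain hydroperoxy keto ester tautomer instead of the cyclic hemiketal, or may ionise the C6 ketal. The fallback replaces kinetic silylation by ketal exchange under thermodynamic control. It sets out from 14, which is stirred with MeOH, HC(OMe)3 and pyridinium p-toluenesulfonate to give methyl 2-[(4R)-4,6-diethyl-3,6-dimethoxy-1,2-dioxan-3-yl]acetate F8. F8 is alkenylated at the more electron-rich C6 as in step 15 to methyl 2-[(4R,6S)-6-[(1E,4R,5E)-2,4-diethylocta-1,5-dien-1-yl]-4,6-diethyl-3-methoxy-1,2-dioxan-3-yl]acetate F9. F9 is reduced as in step 16, here with one equivalent of Me3SiOTf, and the route is rejoined at 31.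

## Further compounds

F1 | step 15 | methyl (4R)-4-ethyl-3,6-dioxooctanoate | CCC(=O)C[C@@H](CC)C(=O)CC(=O)OC
F2 | step 15 | methyl (4R,7E,10R,11E)-4,6,8,10-tetraethyl-6-hydroxy-3-oxotetradeca-7,11-dienoate (C6 epimers) | CC/C=C/[C@H](CC)C/C(=C/C(O)(CC)C[C@@H](CC)C(=O)CC(=O)OC)CC
F3 | step 15 | methyl 2-[(4R)-6-[(1E,4R,5E)-2,4-diethylocta-1,5-dien-1-yl]-4,6-diethyl-3-hydroxy-1,2-dioxan-3-yl]acetate (C6 epimers) | CC/C=C/[C@H](CC)C/C(=C/C1(CC)C[C@@H](CC)C(O)(CC(=O)OC)OO1)CC
F4 | step 16 | (3R)-1,3-diethylcyclobut-1-ene | CCC1=C[C@H](CC)C1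
F5 | step 16 | (4R)-4,6-diethyl-6-methoxy-1,2-dioxan-3-ol (C3 and C6 epimers) | CCC1(OC)C[C@@H](CC)C(O)OO1
F6 | step 16 | methyl (2E,4R)-4-ethyl-6-hydroperoxy-6-methoxyoct-2-enoate | CCC(OC)(OO)C[C@@H](CC)/C=C/C(=O)OC
F7 | step 16 | methyl 2-[(3S,4R)-4,6-diethyl-6-methoxy-1,2-dioxan-3-yl]acetate (C6 epimers) | CCC1(OC)C[C@@H](CC)[C@H](CC(=O)OC)OO1
F8 | step 8 | methyl 2-[(4R)-4,6-diethyl-3,6-dimethoxy-1,2-dioxan-3-yl]acetate (C3 and C6 epimers) | CCC1(OC)C[C@@H](CC)C(OC)(CC(=O)OC)OO1
F9 | step 8 | methyl 2-[(4R,6S)-6-[(1E,4R,5E)-2,4-diethylocta-1,5-dien-1-yl]-4,6-diethyl-3-methoxy-1,2-dioxan-3-yl]acetate (C3 epimers) | CC/C=C/[C@H](CC)C/C(=C/[C@]1(CC)C[C@@H](CC)C(OC)(CC(=O)OC)OO1)CC
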